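All runs are calculated for substances that don't exist; noise was put on by code.

Late in the earlier runs the target drifts down towards a level, and ochre, with more free base, holds more of it than violet: 27.6% against 21.0% at 120 s.

the same everywhere: electrophile 0.083 M

|  | free base | protonated nucleophile | protic impurity | remark | time |
|---|---|---|---|---|---|
| violet | 0.11 M | 0.083 M | 0.083 M | run made earlier |  |
| ochre | 0.13 M | 0.083 M | 0.083 M | run made earlier |  |
| elm | 0.120 M | 0.0830 M | 0.0830 M |  | 3.0 min |
| ash | 0.160 M | 0.0830 M | 0.0830 M |  | 3.0 min |

- violet (time / s: electrophile / %, target / %): 10.0: 64.4, 36.1; 15.0: 66.2, 34.8; 25.0: 69.4, 31.0; 40.0: 72.5, 27.8; 50.0: 74.1, 26.2; 80.0: 76.7, 23.8; 120: 79.6, 21.0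
- ochre (time / s: electrophile / %, target / %): 20.0: 62.7, 37.5; 40.0: 67.0, 32.7; 50.0: 68.1, 31.3; 80.0: 71.1, 29.1; 90.0: 71.3, 28.7; 120: 72.1, 27.6

(scatter of a reading: 0.3 percentage points)



- part of the electrophile that has reacted at the end, elm
- part of the electrophile that has reacted at the end, ash
- what raising the concentration of free base from its lowest to its highest value here does to the part of the electrophile that has reacted (changes below 5 percentage points count as none) (no change / it rises / it falls)

Is 3.0 min late enough? Ochre's target readings fell by 1.1 percentage points between 90.0 s and 120 s, less than the 5 points that count as a change, and 3.0 min lies past that last reading, so we reckon elm and ash as if at their resting levels.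

How much base can the target draw on? We take the protic impurity to consume free base one for one, which leaves as spare base 0.0470 M in ochre, 0.0370 M in elm and 0.0770 M in ash.

How does spare base divide? Ochre's last reading is 0.02291 M of target. We define the balance number, an apparent equilibrium constant, as target times impurity charged plus target, over electrophile times protonated nucleophile times free base left: 27.9 M⁻¹.

Rearranged, target is spare base over one plus a split, and the split, impurity charged plus target over the balance number times electrophile times protonated nucleophile, itself depends on target, so we iterate. Elm starts from ochre's share of spare base, 0.01803 M, and goes round to 0.01991 M, then 0.01920 M, which is 23.1%. Ash starts at 0.03753 M and swings to 0.02492 M, so their mean, 0.03122 M, goes back in and gives 0.03046 M, which is 36.7%. The gap of 14 points exceeds the margin, so conversion rises.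

The forecast, a little above our figures, gave 23.8% for elm and 37.5% for ash, it rises, holding that “Three minutes is essentially at plateau”.

The flask gives 22.7% for elm and 39.6% for ash: it rises, by 17 points.

    electrophile + nucleophile ⇌ acid set free + target (K = 0.500, k = 7.70 M⁻¹ s⁻¹)
    nucleophile + acid set free ⇌ protonated nucleophile, settled at all times (K = 11000 M⁻¹)
    acid set free + free base ⇌ salt of the base, settled at all times (K = 3400 M⁻¹)
    protic impurity + free base → quenched reagent (k = 3.30 M⁻¹ s⁻¹)

At 3.00 min the protic impurity stands at 0.043% of its charge in ash, less than the 3.3% in elm. Elm's result put into the balance number returns 25.7 M⁻¹, against 27.9 M⁻¹ from ochre. For the flask like elm but with 0.21 M of electrophile, two rounds from elm's target give 0.02844 M, then 0.02636 M, or 12.6%, and that flask gives 10.6%.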